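1. At early times, 2.50 h in, the dawn run reads target 3% and the dusk run 2% of the solid substrate charged. I therefore treat what the coupling partner loses as a correction to its charge.

in all of them: solid substrate 11 mM

| run | coupling partner | remark | time |
|---|---|---|---|
| dawn | 6.6 mM | run made earlier |  |
| dusk | 9.9 mM | run made earlier |  |
| flask | 13.2 mM |  | 10 h |

| run | time / h | target / % | starting material / % | solid substrate / % |
|---|---|---|---|---|
| dawn | 2.50 | 3 | 19 | 82 |
| dawn | 5.00 | 6 | 29 | 64 |
| dawn | 8.00 | 9 | 37 | 52 |
| dawn | 10.0 | 15 | 42 | 43 |
| dusk | 2.50 | 2 | 15 | 80 |
| dusk | 5.00 | 5 | 30 | 64 |
| dusk | 8.00 | 10 | 39 | 50 |
| dusk | 10.0 | 14 | 39 | 42 |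

(each reading ± 2 percentage points)

1. concentration of target at 10 h, in mM
2. concentration of starting material at 10 h, in mM
3. concentration of solid substrate at 10 h, in mM
4. concentration of coupling partner at 10 h, in mM

- as a solid, counted per litre of solution: solid substrate
- what was read earlier has a scatter of 2 percentage points, one standard deviation
- candidate steps: starting material + coupling partner <-> target; starting material + 2 coupling partner -> side product; solid substrate <-> starting material
- at the start none of the solid substrate is in solution
- starting material means what is dissolved; the solid is not counted in it

2. Each target takes one coupling partner and each side product two. In the flask, the fraction of partner left is one minus r times (P plus two Q), where P and Q are the target and side product as fractions of the solid charge. Here r, the exchange rate, is the solid charge over the partner charge, 0.833, the inverse of the equivalents charged.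

3. Q is not read, so I take it from the gap in the mass balance: one minus the target, starting material and solid substrate readings. Starting material and solid substrate therefore enter this sum through that gap.

4. A scatter of 2 percentage points in P moves the fraction left by 1.7 points, and the same scatter in Q moves it by 3.3 points. An error of 2 points in one run's final reading of starting material or solid substrate moves the gap averaged over the two runs, and with it the fraction left by 1.7 points.

5. For P, the mean reading at 10.0 h is 14.5%, and scaling the dusk reading by the partner charges gives 18.7%. For Q, I take the mean gap in the two balances, 2.50%.

6. With the gap as read, my reckoning leaves 80.3% to 83.7% of the partner in the flask; this band spans the two values of P and does not include the scatter of the gap.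

7. The forecast gives target 1.9 mM, starting material 4.2 mM, solid substrate 4.5 mM and coupling partner 10.4 mM, noting that “The solid falls almost identically in both runs”. Its partner figure is 78.8% of the charge, lower than my band.

8. The flask gives target 2.15 mM, starting material 4.13 mM, solid substrate 4.51 mM and coupling partner 10.6 mM, each within the forecast's range.

    starting material + coupling partner ⇌ target (K = 68.0 L mol⁻¹, k = 0.00375 L mol⁻¹ s⁻¹)
    starting material + 2 coupling partner → side product (k = 0.0160 L² mol⁻² s⁻¹)
    solid substrate ⇌ starting material, rate k3*(cs3 - [starting material]) while solid is left; crystals form when [starting material] > cs3 (solubility = 6.20 mM, k = 5.12 × 10⁻⁵ s⁻¹)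

While solid substrate fell in the flask from 90.5% at 1.00 h to 41.0% at 10.0 h, starting material was made 2.36 times faster than it was used up at 3.71 h, each step taken net. By 10.0 h the flask held 19.5% target and 1.91% side product, and at 0.833 these leave 80.6% of the partner. In the neighbouring flask with 33 mM of partner, the exchange rate is 0.333, and 35.5% target with 8.92% side product leave 82.2%, against a simulated 82.2%.

The runs come from a simulation for substances that don't exist, and the scatter is random.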